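Late in a run, once G stands in the vessel, the step where Z meets G competes with the pairing into Z2, so I read these two vessels by the ratio of G to Z rather than by the clock.

the same everywhere: Z 0.40 M
- red: a single well-mixed tank run continuously and read at steady state, 15 s in it on average
- teal: a closed flask charged with all of it at once and left for 15 s; time 15 s

    Z → G (k1 = 0.00146 s⁻¹)
    2 Z → Z2 (k2 = 0.0585 L mol⁻¹ s⁻¹)
    Z + G → 2 G (k3 = 0.381 L mol⁻¹ s⁻¹)

- percent here means Z units held: one Z2 counts as two
- for a step with 2 of a species take k times the square, and two of it per event
- the stated concentrations are those of everything mixed, before any reaction; amounts are the same in each set-up
- run time (teal): 15 s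

- the set-up with the highest amount of G at the outlet or at the end, in percent of the Z put in ("none" if the first two lie within 2 percentage points) (red / teal / none)
- amount of G at the outlet or at the end, in percent of the Z put in, red
- amount of G at the outlet or at the end, in percent of the Z put in, teal

One thing looks wrong at first: the constant of the step where Z meets G is 6.51 times that of the pairing into Z2, yet at the start of teal a mere 3.03% of the Z lost becomes G. The two go together because that step needs G, teal starts without any, and the seeding is slow, its half-life of 7.9 min being far longer than the 15 s of the run. Per Z, the step where Z meets G runs at its constant times G, and pairing removes Z at 2 times its constant times Z, so, leaving the seeding aside, these two shares are equal where G over Z reaches 2 times the pairing constant over the constant of the step where Z meets G, the even ratio of 0.307, a selectivity factor of one.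

In teal I let pairing set Z, which gives 0.235 M at the end, and G plus a seed term of 0.00383 M then grows as starting Z over present Z, raised to one over the even ratio. That gives G 0.0178 M, or 4.46%, at a ratio of 0.0757, below even. In red, G leaves once per 15 s on average and must be remade about as fast, which puts Z near 0.175 M. The balance of Z units then leaves G at 0.171 M, or 42.8%, at a ratio of 0.977, above even.

The forecast names red, with 44.3% in red and 4.3% in teal, on the grounds that the tank wins by “holding every bit of feed at the G-rich outlet condition”; its red figure stands above mine and its teal figure below mine.

The run gives red as the better set-up, with G at 44.3% in red and 4.29% in teal, and with Z in the red tank at 0.171 M, so that G over Z there reads 1.03, which is 3.37 times the even ratio. Teal left for 150 s holds 40.4% as G, the other Z units are 59.6% of the charge, so its ratio is 0.678 or higher, and its G still stands 3.9 percentage points below red, outside the margin of 2 points.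

(The numbers of this flask were set for the occasion; the run is a simulation.)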